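**Plan**

- Locants: C1' (OCH2), C2'/C3' (oxirane), C4' (CH2), C5' (lactone CH–O), C6', C7' (carbinol), C8' (lactone C=O). The retrosynthesis cuts, in order: the aryl ether O–C1' (Mitsunobu); the oxirane (epoxidation of a Z-allylic alcohol); the lactone acyl bond C8'–O (transacylation); C4'–C5' together with a temporary C1'–O bond (hetero-Diels–Alder); and C6'–C7' (enolate allylation of a lactic acid acetal).
- Enabling feature: C1' and C4' are cis on the oxirane, and oxygen sits on both C1' and C5'. The six atoms O–C1'–C2'–C3'(CH3)–C4'–C5' are therefore a latent 4-methyl-3,6-dihydro-2H-pyran, the [4+2] retron of a 1-alkoxy-isoprene and an aldehyde. The ring fixes the cis alkene.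
- Forward ring order: dioxolanone ring (temporary; carries C7', masks the acid and the tertiary OH) → dihydropyran ring (temporary; key step) → pyran opened by hydrolysis and reduction while the γ-lactone closes and the dioxolanone is discarded → oxirane → coumarin attached last.
- Stereochemistry: C7' from (R)-lactic acid by self-regeneration of stereocentres; C5' from the chiral chromium catalyst in the cycloaddition; alkene geometry from the ring; C2'/C3' from L-(+)-tartrate-controlled epoxidation.

Key step: step 6

**Remarks**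

- Catalyst A is CrCl(L), the chloride complex of trivalent chromium with L = the dianion of the tridentate Schiff base (1R,2S)-1-{[3-(1-adamantyl)-2-hydroxy-5-methylbenzylidene]amino}indan-2-ol.
- Assumption: the (1R,2S) series of catalyst A is taken to expose the Re face of a bound aldehyde RCH2CHO to a 1-alkoxydiene, as for simple alkoxyacetaldehydes. If the sense is the opposite, the mirror-image catalyst is used with no other change.

**Route**

Step 1
Reactants: 1 (R)-lactic acid; 2 pivaldehyde
Product: 3 (2R,5R)-2-tert-butyl-5-methyl-1,3-dioxolan-4-one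
Conditions: p-TsOH·H2O (cat.), H2SO4 (cat.), pentane, reflux, water separator; crystallisation from pentane/Et2O at −78 °C
Reagents that add atoms: none
Why: Acid-catalysed acetalisation of the α-hydroxy acid under thermodynamic control should favour the cis acetal, which is purified by cold crystallisation, so that the lactate stereocentre is copied onto the acetal carbon (first stage of the Seebach self-regeneration of stereocentres).

Step 2
Reactants: 3 (2R,5R)-2-tert-butyl-5-methyl-1,3-dioxolan-4-one
Product: 5 (2R,5S)-2-tert-butyl-5-methyl-5-(prop-2-en-1-yl)-1,3-dioxolan-4-one, via lithium enolate 4 (not isolated)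
Conditions: LiN(i-Pr)2, THF, −78 °C; allyl bromide, −78 → −30 °C
Reagents that add atoms: allyl bromide C=CCBr
Why: The planar enolate keeps only the acetal stereocentre, and allyl bromide should enter trans to tert-butyl (Seebach alkylation), which sets the quaternary carbon C7' with methyl cis to tert-butyl.

Step 3
Reactants: 5 (2R,5S)-2-tert-butyl-5-methyl-5-(prop-2-en-1-yl)-1,3-dioxolan-4-one
Product: 7 2-[(2R,4S)-2-tert-butyl-4-methyl-5-oxo-1,3-dioxolan-4-yl]acetaldehyde, via ozonide 6 (not isolated)
Conditions: O3, CH2Cl2, −78 °C; PPh3, −78 °C → rt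
Reagents that add atoms: ozone [O-][O+]=O
Why: Ozonolysis of the terminal alkene with neutral reductive work-up should give the aldehyde while sparing the dioxolanone and avoiding base-induced β-elimination of the acetal oxygen.

Step 4
Reactants: 8 3-methylbut-2-enal
Product: 9 1,1-dimethoxy-3-methylbut-2-ene
Conditions: HC(OMe)3, NH4NO3 (cat.), MeOH, rt
Reagents that add atoms: trimethyl orthoformate COC(OC)OC
Why: Orthoester-driven acetalisation under a weak ammonium-salt acid should give the dimethyl acetal without conjugate addition of methanol.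

Step 5
Reactants: 9 1,1-dimethoxy-3-methylbut-2-ene
Product: 10 (1E)-1-methoxy-3-methylbuta-1,3-diene
Conditions: TMSOTf, i-Pr2NEt, CH2Cl2, −20 °C → rt; distillation
Reagents that add atoms: none
Why: The silyl triflate ionises the acetal to the conjugated oxocarbenium ion and the hindered amine removes a γ-methyl proton (enol ether formation from an acetal as a 1,4-elimination), the E enol ether following from the extended ion.

Step 6
Reactants: 7 2-[(2R,4S)-2-tert-butyl-4-methyl-5-oxo-1,3-dioxolan-4-yl]acetaldehyde; 10 (1E)-1-methoxy-3-methylbuta-1,3-diene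
Product: 11 (2R,5S)-2-tert-butyl-5-{[(2R,6S)-6-methoxy-4-methyl-3,6-dihydro-2H-pyran-2-yl]methyl}-5-methyl-1,3-dioxolan-4-one
Conditions: catalyst A (5 mol %), 4 Å molecular sieves, neat (10, 1.5 equiv), rt; chromatography on Et3N-deactivated silica
Reagents that add atoms: none
Why: The chromium Lewis acid binds the aldehyde oxygen of 7 and the electron-rich 1-methoxydiene adds in a concerted, asynchronous [4+2] hetero-Diels–Alder reaction in which the diene terminus remote from OMe (largest HOMO coefficient, C4') bonds to the carbonyl carbon (C5') and the carbonyl oxygen bonds to the methoxy-bearing carbon (C1'), so the regiochemistry is fixed electronically. The closest known reaction type is the Jacobsen-type oxa-Diels–Alder reaction of 1-alkoxybutadienes with unactivated aliphatic aldehydes under chromium Schiff-base catalysis. The one ring closed, the 3,6-dihydro-2H-pyran, forms by [4+2] cycloaddition on the s-cis diene, so the new C2'=C3' double bond must emerge cis inside the ring, which fixes the later Z geometry. The carbinol centre C5' is set by the catalyst, which should expose the Re face of the bound aldehyde and override the weak bias of the remote quaternary dioxolanone carbon; the acetal centre follows from the endo transition state (2,6-cis) and is erased later. The step needs chemoselectivity for the aldehyde over the dioxolanone carbonyl, secured by the much higher Lewis basicity and electrophilicity of the unhindered aldehyde; it also needs the cyclic pathway rather than an open-chain vinylogous aldol, secured by the methyl enol ether, which has no transferable silyl group.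

Step 7
Reactants: 11 (2R,5S)-2-tert-butyl-5-{[(2R,6S)-6-methoxy-4-methyl-3,6-dihydro-2H-pyran-2-yl]methyl}-5-methyl-1,3-dioxolan-4-one
Product: 14 (3S,5R)-3-hydroxy-5-[(2Z)-4-hydroxy-2-methylbut-2-en-1-yl]-3-methyloxolan-2-one, via lactol 12 (not isolated), via diol 13 (not isolated)
Conditions: 0.1 M aq. HCl, THF, 0 °C, then NaHCO3; NaBH4, CeCl3·7H2O, MeOH, −40 → 0 °C, aq. NH4Cl; DBU (cat.), CH2Cl2, rt
Reagents that add atoms: water O
Why: Mild hydrolysis of the allylic methyl acetal gives lactol 12, whose small equilibrium share of Z-hydroxy-enal is reduced 1,2 by NaBH4/CeCl3 (Luche reduction) to diol 13 with the ring-derived Z geometry intact, and base-catalysed 5-exo-trig attack of the C5' hydroxyl on the activated dioxolanone carbonyl then closes the γ-lactone with retention at C5' and C7' while expelling pivaldehyde and baring the tertiary alcohol.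

Step 8
Reactants: 14 (3S,5R)-3-hydroxy-5-[(2Z)-4-hydroxy-2-methylbut-2-en-1-yl]-3-methyloxolan-2-one
Product: 15 (3S,5S)-3-hydroxy-5-{[(2R,3S)-3-(hydroxymethyl)-2-methyloxiran-2-yl]methyl}-3-methyloxolan-2-one
Conditions: Ti(O-i-Pr)4 (20 mol %), diisopropyl L-(+)-tartrate (24 mol %), t-BuOOH (anhydrous, decane), 4 Å molecular sieves, CH2Cl2, −20 °C; aq. citric acid work-up
Reagents that add atoms: tert-butyl hydroperoxide CC(C)(C)OO
Why: Sharpless asymmetric epoxidation: with the primary allylic alcohol bound to the Ti(O-i-Pr)4/L-(+)-tartrate/t-BuOOH system, oxygen should be delivered to the 2'Re,3'Re face of the Z-alkene, as with nerol, which sets the (2'S,3'R) oxirane with C1' and C4' cis under reagent control.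

Step 9
Reactants: 15 (3S,5S)-3-hydroxy-5-{[(2R,3S)-3-(hydroxymethyl)-2-methyloxiran-2-yl]methyl}-3-methyloxolan-2-one; 16 7-hydroxy-2H-chromen-2-one (umbelliferone)
Product: 17 7-{[(2S,3R)-3-{[(2S,4S)-4-hydroxy-4-methyl-5-oxooxolan-2-yl]methyl}-3-methyloxiran-2-yl]methoxy}-2H-chromen-2-one
Conditions: PPh3, DIAD, THF, 0 °C → rt
Reagents that add atoms: none
Why: Mitsunobu etherification: the acidic phenol of 16 displaces the activated primary carbinol, the tertiary alcohol cannot form a reactive oxyphosphonium ion, and the near-neutral conditions spare the epoxide and both lactones, no stereocentre being touched.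

**Compound list**

1 | (R)-lactic acid [(2R)-2-hydroxypropanoic acid] | C[C@@H](O)C(=O)O | starting material
2 | pivaldehyde (2,2-dimethylpropanal) | CC(C)(C)C=O | starting material
3 | (2R,5R)-2-tert-butyl-5-methyl-1,3-dioxolan-4-one (cis) | C[C@H]1O[C@@H](C(C)(C)C)OC1=O | intermediate
4 | lithium (2R)-2-tert-butyl-5-methyl-1,3-dioxol-4-olate (lithium enolate of 3) | CC1=C(O[Li])O[C@H](C(C)(C)C)O1 | intermediate
5 | (2R,5S)-2-tert-butyl-5-methyl-5-(prop-2-en-1-yl)-1,3-dioxolan-4-one | C[C@@]1(CC=C)O[C@@H](C(C)(C)C)OC1=O | intermediate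
6 | (2R,5S)-2-tert-butyl-5-methyl-5-[(1,2,4-trioxolan-3-yl)methyl]-1,3-dioxolan-4-one (ozonide, mixture at the trioxolane carbon) | C[C@@]1(CC2OCOO2)O[C@@H](C(C)(C)C)OC1=O | intermediate
7 | 2-[(2R,4S)-2-tert-butyl-4-methyl-5-oxo-1,3-dioxolan-4-yl]acetaldehyde | C[C@@]1(CC=O)O[C@@H](C(C)(C)C)OC1=O | intermediate
8 | 3-methylbut-2-enal | CC(C)=CC=O | starting material
9 | 1,1-dimethoxy-3-methylbut-2-ene | COC(OC)C=C(C)C | intermediate
10 | (1E)-1-methoxy-3-methylbuta-1,3-diene | CO/C=C/C(C)=C | intermediate
11 | (2R,5S)-2-tert-butyl-5-{[(2R,6S)-6-methoxy-4-methyl-3,6-dihydro-2H-pyran-2-yl]methyl}-5-methyl-1,3-dioxolan-4-one | C[C@@]1(C[C@H]2CC(C)=C[C@@H](OC)O2)O[C@@H](C(C)(C)C)OC1=O | intermediate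
12 | (2R,5S)-2-tert-butyl-5-{[(2R)-6-hydroxy-4-methyl-3,6-dihydro-2H-pyran-2-yl]methyl}-5-methyl-1,3-dioxolan-4-one (lactol, anomer mixture) | C[C@@]1(C[C@H]2CC(C)=CC(O)O2)O[C@@H](C(C)(C)C)OC1=O | intermediate
13 | (2R,5S)-2-tert-butyl-5-[(2R,4Z)-2,6-dihydroxy-4-methylhex-4-en-1-yl]-5-methyl-1,3-dioxolan-4-one | C[C@@]1(C[C@H](O)C/C(C)=C\CO)O[C@@H](C(C)(C)C)OC1=O | intermediate
14 | (3S,5R)-3-hydroxy-5-[(2Z)-4-hydroxy-2-methylbut-2-en-1-yl]-3-methyloxolan-2-one | C[C@]1(O)C[C@@H](C/C(C)=C\CO)OC1=O | intermediate
15 | (3S,5S)-3-hydroxy-5-{[(2R,3S)-3-(hydroxymethyl)-2-methyloxiran-2-yl]methyl}-3-methyloxolan-2-one | C[C@]1(O)C[C@@H](C[C@@]2(C)O[C@H]2CO)OC1=O | intermediate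
16 | 7-hydroxy-2H-chromen-2-one (umbelliferone) | O=c1ccc2ccc(O)cc2o1 | starting material
17 | 7-{[(2S,3R)-3-{[(2S,4S)-4-hydroxy-4-methyl-5-oxooxolan-2-yl]methyl}-3-methyloxiran-2-yl]methoxy}-2H-chromen-2-one | C[C@]1(O)C[C@@H](C[C@@]2(C)O[C@H]2COc2ccc3ccc(=O)oc3c2)OC1=O | target

**Count**

Total steps: 9. Longest linear sequence: 7 (steps 1, 2, 3, 6, 7, 8, 9).

**Steps most likely to fail, with fallbacks**

Step 6. The cycloaddition may be slow for the β-quaternary aldehyde, so that diene decomposition or β-elimination of the acetal oxygen from 7 outruns it. Facial selectivity may also erode if the resident quaternary centre opposes the catalyst. The fallback sets out from diene 10 and enolate 4 (made from 3) and comes back at 11. Diene 10 and commercial (tert-butyldimethylsilyloxy)acetaldehyde (CC(C)(C)[Si](C)(C)OCC=O), an unhindered achiral aldehyde of the class for which this catalyst is best established, undergo the same catalysed cycloaddition to give tert-butyl{[(2R,6S)-6-methoxy-4-methyl-3,6-dihydro-2H-pyran-2-yl]methoxy}dimethylsilane F1. n-Bu4NF in THF frees [(2R,6S)-6-methoxy-4-methyl-3,6-dihydro-2H-pyran-2-yl]methanol F2. Tf2O and 2,6-lutidine in CH2Cl2 at −78 °C give [(2R,6S)-6-methoxy-4-methyl-3,6-dihydro-2H-pyran-2-yl]methyl trifluoromethanesulfonate F3. F3 alkylates lithium enolate 4 trans to tert-butyl (THF, −78 °C) to give 11. The two halves are then joined at C6'–C7' by enolate alkylation, and the cycloaddition runs without double stereodifferentiation.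

Step 7. In aqueous acid the ring-opened Z-hydroxy-enal may isomerise to the E isomer, or water may add at C3' of the conjugated oxocarbenium ion (allylic transposition), before borohydride traps the aldehyde. The fallback sets out from 11 and comes back at 14. Jones oxidation (CrO3, H2SO4, acetone, 0 °C) oxidises the lactol as fast as it forms and gives (6R)-6-{[(2R,4S)-2-tert-butyl-4-methyl-5-oxo-1,3-dioxolan-4-yl]methyl}-4-methyl-5,6-dihydro-2H-pyran-2-one F4, in which the Z geometry is locked in a stable unsaturated δ-lactone. LiOH in aqueous THF opens both acyl rings with loss of pivaldehyde, and acidification gives (2Z,5R,7S)-5,7-dihydroxy-3,7-dimethyloct-2-enedioic acid F5. Under acid F5 should close the five-membered lactone on the non-conjugated carboxyl to give (2Z)-4-[(2R,4S)-4-hydroxy-4-methyl-5-oxooxolan-2-yl]-3-methylbut-2-enoic acid F6. The free acid is then reduced chemoselectively through its mixed anhydride (i-BuOCOCl, N-methylmorpholine, THF, −15 °C; then NaBH4, H2O) to 14, the lactone being left untouched.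

Step 8. Face selectivity and turnover of the titanium-mediated epoxidation may be poor on a Z-trisubstituted allylic alcohol that also carries a chelating α-hydroxy lactone and remote stereocentres. The Lewis acid may also promote opening of the tertiary epoxide carbon by the cis-disposed C7' hydroxyl. The fallback sets out from 14 and comes back at 17, reversing the last two operations and avoiding the titanium reagent. Mitsunobu coupling of 14 with 16 (PPh3, DIAD, THF) gives 7-{[(2Z)-4-[(2R,4S)-4-hydroxy-4-methyl-5-oxooxolan-2-yl]-3-methylbut-2-en-1-yl]oxy}-2H-chromen-2-one F7. The isolated, electron-rich trisubstituted alkene of F7 is then epoxidised by a chiral dioxirane (Shi epoxidation: KHSO5, K2CO3 buffer, MeCN/dimethoxymethane/H2O, 0 °C), using the enantiomer of the fructose-derived ketone catalyst whose spiro transition state delivers oxygen to the 2'Re,3'Re face, to give 17. The electron-poor coumarin double bond should be inert to the dioxirane.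

**Further compounds**

F1 | step 6 | tert-butyl{[(2R,6S)-6-methoxy-4-methyl-3,6-dihydro-2H-pyran-2-yl]methoxy}dimethylsilane | CC(C)(C)[Si](C)(C)OC[C@H]1CC(C)=C[C@@H](OC)O1
F2 | step 6 | [(2R,6S)-6-methoxy-4-methyl-3,6-dihydro-2H-pyran-2-yl]methanol | OC[C@H]1CC(C)=C[C@@H](OC)O1
F3 | step 6 | [(2R,6S)-6-methoxy-4-methyl-3,6-dihydro-2H-pyran-2-yl]methyl trifluoromethanesulfonate | O=S(=O)(OC[C@H]1CC(C)=C[C@@H](OC)O1)C(F)(F)F
F4 | step 7 | (6R)-6-{[(2R,4S)-2-tert-butyl-4-methyl-5-oxo-1,3-dioxolan-4-yl]methyl}-4-methyl-5,6-dihydro-2H-pyran-2-one | C[C@@]1(C[C@H]2CC(C)=CC(=O)O2)O[C@@H](C(C)(C)C)OC1=O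
F5 | step 7 | (2Z,5R,7S)-5,7-dihydroxy-3,7-dimethyloct-2-enedioic acid | C[C@](O)(C[C@H](O)C/C(C)=C\C(=O)O)C(=O)O
F6 | step 7 | (2Z)-4-[(2R,4S)-4-hydroxy-4-methyl-5-oxooxolan-2-yl]-3-methylbut-2-enoic acid | C[C@]1(O)C[C@@H](C/C(C)=C\C(=O)O)OC1=O
F7 | step 8 | 7-{[(2Z)-4-[(2R,4S)-4-hydroxy-4-methyl-5-oxooxolan-2-yl]-3-methylbut-2-en-1-yl]oxy}-2H-chromen-2-one | C[C@]1(O)C[C@@H](C/C(C)=C\COc2ccc3ccc(=O)oc3c2)OC1=O
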